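## Analysis of the target

Kushenol U is a flavanone: ring A (a phloroglucinol-type benzene) is fused to the dihydropyranone ring C, ring B is a 4-hydroxyphenyl group on C2, O5 is a methyl ether, O7 is a free phenol, and C8 carries a lavandulyl chain, numbered here C1'' (benzylic CH2), C2'' (stereocentre), C3''–C4''=C5'' (prenyl arm) and C8''(=C9'')–C10'' (isopropenyl arm). The two stereocentres, C2 (S) and C2'' (R), lie five bonds apart through O1, C8a, C8 and C1'', so neither can direct the other and each has to be set by a catalyst. C2 is labile, because base opens ring C by a retro-oxa-Michael reaction that the free 4'-phenol assists, and it is therefore best made late. Both chain alkenes are acid-sensitive, since a neighbouring phenol oxygen can add to the tertiary cation formed from the isopropenyl group, and they must also pass untouched through every metal-catalysed step. Ring A is fully differentiated, so C6 has to be told from C8 and the three oxygens from one another. The hardest element is C2'', an acyclic tertiary carbon with three carbon substituents and no heteroatom nearby to guide its formation. The plan rests on the unit C8–C1''–C2''(–C8''): an aryl–CH2–CH fragment whose CH carbon bears an alkenyl group, which is what remains when a vinylboron ate complex accepts an aryl group at its terminal carbon while a group moves from boron to the boron-bearing carbon.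

## Retrosynthetic reasoning

**21 to 20.** The final operation removes the two methoxymethyl groups from O7 and O4'. The ring A acetal is the same group that directs the metalations earlier, so no protecting-group exchange is needed along the way.

**20 to 18 and 19.** The C2–C1' bond is cut. Adding the ring B aryl group of 19 to the C2=C3 bond of chromone 18 creates C2 in a C–C bond-forming event under ligand control. Closing ring C by addition of a phenol to an open-chain enone would instead set C2 in a reversible step. The forward reaction has to choose the enone alkene over both chain alkenes and deliver the 2S face.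

**18 to 16 (through 17).** O1–C2 and C2–C3 are cut. C2 is introduced as a single carbon at the formic acid oxidation level, which condenses with the acetyl methyl group to give enaminone 17. The ortho phenol then closes ring C with loss of the amino group. Only one free phenol, ortho to the acetyl group, is required.

**16 to 15 to 13 (through 14).** The C4–C4a bond is cut. In 13 the two free ring positions are interchanged by rotation of the symmetrical ring about its bond to C1'', so metalation and acetylation can give only one compound. The price is that the two acetals, identical until now, must be distinguished. The one beside the new carbonyl group is cleaved selectively to give 16.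

**13 to 11 and 12.** The C3''–C4'' bond is cut, an sp3–sp2 coupling of the primary boronate 11 with the alkenyl bromide 12. This brings in the prenyl terminus as a commodity C4 piece and leaves the stereocentre untouched.

**11 to 9 (through 10).** The C2''–C3'' bond is cut by removing one CH2 from between carbon and boron. The forward step is a carbenoid insertion into the C–B bond, which keeps the configuration of the migrating carbon. It connects the chain to a precursor that has boron directly on C2''.

**9 to 4, 6 and 7 (through 8).** This is the central disconnection: C8–C1'' and C2''–C8'' are cut together. Compound 9 falls apart into the symmetrical aryl iodide 4, the two-carbon vinylboronate 6 and the organolithium 7, all achiral. The forward reaction must make both bonds and the C2'' centre in one catalytic event. Cutting here, rather than at C1''–C2'' or at a chain C–O bond, removes any need for an enantiopure lavandulyl building block. The boron left on C2'' is the handle for the two chain-extending steps above.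

**4 to 2 to 1 (through 3); 7 from 5.** The iodide 4 comes from metalation of 2 between its two acetal groups, the most activated position. Compound 2 is the bis-acetal of the commercial diol 1. The symmetry of 4 removes the C6 versus C8 question. The organolithium 7 is made from the bromide 5 immediately before use.

## Alternatives that were turned down

**Alternative 1:** Ring A itself is opened at C8–C8a and C6–C7. It would be assembled from 3-methoxycyclobut-2-en-1-one A1 and the triisopropylsilyl ynol ether A2, which already carries the (R)-lavandulyl chain.
- Forward key step: heating A1 with A2 sets off a pericyclic cascade (four-electron ring opening of A1, [2+2] addition to the alkyne of A2, a second four-electron opening and a six-electron closure). It should end in the phenol A3, 2-[(R)-lavandulyl]-5-methoxy-3-(triisopropylsilyloxy)phenol.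
- For it: the substitution pattern of A3 follows from the mechanism, and the two oxygens flanking C8 emerge differentiated (free OH at C8a, silyl ether at C7). On this point it is stronger than the chosen route, which has to separate two identical acetals in step 7.
- Against it: C2'' must already be present in A2, so the stereocentre is only moved into the synthesis of a sensitive ynol ether. The two chain alkenes sit within reach of the reactive intermediates of the cascade at high temperature. C4 is still absent from A3 and must then be placed on C4a rather than C6.
- Comparison: the chosen strategy makes C2'' and attaches the chain in one catalytic step from achiral materials, and pays for this with the later acetal discrimination.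

**Alternative 2:** O1–C8a and C4–C4a are cut together. Ring A would come from the ortho-silyl aryl triflate A4, which a fluoride source converts into the aryne A5.
- Forward key step: A5 takes up the cinnamic acid A6, (E)-4-(methoxymethoxy)cinnamic acid. The carboxylate oxygen of A6 adds to C8a and the acyl group then shifts to C4a, giving the 2'-hydroxychalcone A7.
- For it: all carbons of ring C and the whole of ring B arrive in one step, with the correct phenol free. On paper this is shorter than steps 6 to 9 here, and it is stronger on convergence.
- Against it: A4 is a pentasubstituted benzene with adjacent silyl and triflate groups and the chain already in place. Its preparation would be longer than the whole first half of the chosen route, and it again presupposes C2''. The addition to A5 must follow the inductive bias of the C5 methoxy group against the bulk of the C8 chain. A7 must then be closed by oxa-Michael addition, which is reversible and poorly controlled for an unactivated chalcone.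
- Comparison: the chosen route sets C2 in a C–C bond-forming step and builds the chain stereocentre catalytically.

**Alternative 3:** The two chain alkenes, C8''=C9'' and C4''=C5'', are disconnected back to the (R)-configured cyclobutene A8 and isobutylene A9.
- Forward key step: under the second-generation Hoveyda–Grubbs catalyst, A8 and A9 should undergo ring-opening cross-metathesis. The strained trisubstituted ring alkene is cleaved and its ends are capped with a methylidene and an isopropylidene group. The product A10 is the same compound as 13.
- For it: it converges on an intermediate of the chosen route, is driven by ring strain, does not touch the stereocentre, and belongs to a well-tested reaction class. In that respect it is stronger than the chosen key step, which is used outside its tested scope.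
- Against it: A8 is a chiral 1,4-disubstituted cyclobutene that needs its own multistep enantioselective synthesis. The two ring termini must also pick up different halves of A9, and double methylidene capping or ring-opening oligomerisation can compete.
- Comparison: from A10 onward the two routes are identical. The chosen strategy offers a shorter approach to 13, five steps from 1, with the stereocentre made from achiral reagents.

Key step: step 3

Assumption: the sense of induction of the two chiral ligands is assigned by analogy with simpler substrates; (Sp,Sp)-MandyPhos, a 1,1'-bis(diarylphosphino)-2,2'-bis[α-(dimethylamino)benzyl]ferrocene, is taken to give R at C2'', and (R)-t-BuPyOx is taken to give S at C2; if either sense is opposite, the mirror-image ligand is used and nothing else changes.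

## Route

Step 1
Reactants: 1 5-methoxyresorcinol
Product: 2 1-methoxy-3,5-bis(methoxymethoxy)benzene
Conditions: NaH, MOMCl, DMF, 0 °C → rt
Reagents that add atoms: chloromethyl methyl ether, COCCl
Why: Double O-alkylation of the phenoxides (Williamson ether synthesis); the acetals later serve as ortho-directing groups.

Step 2
Reactants: 2 1-methoxy-3,5-bis(methoxymethoxy)benzene
Product: 4 2-iodo-5-methoxy-1,3-bis(methoxymethoxy)benzene, via aryllithium 3 (not isolated)
Conditions: n-BuLi, THF, 0 °C; then I2, −78 °C → rt
Reagents that add atoms: iodine, II
Why: Directed ortho-metalation: the hydrogen between the two acetal groups should be removed selectively because both oxygens chelate lithium and an acetal directs more strongly than methoxy; iodinolysis of the aryllithium gives the symmetrical iodide.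

Step 3
Reactants: 4 2-iodo-5-methoxy-1,3-bis(methoxymethoxy)benzene; 5 2-bromopropene; 6 vinylboronic acid pinacol ester
Product: 9 (R)-2-{1-[4-methoxy-2,6-bis(methoxymethoxy)phenyl]-3-methylbut-3-en-2-yl}-4,4,5,5-tetramethyl-1,3,2-dioxaborolane, via isopropenyllithium 7 (not isolated), via vinyl(isopropenyl)borate complex 8 (not isolated)
Conditions: 5, t-BuLi (2 equiv), Et2O, −78 °C; 6, −78 °C → rt; solvent change to THF; 4, Pd(OAc)2 (cat.), (Sp,Sp)-MandyPhos (cat.), NaOTf, 60 °C
Reagents that add atoms: none
Why: Proposed new method: zerovalent palladium inserts into the C–I bond of 4 to give an aryl complex of divalent palladium, NaOTf strips the halide so that the cationic metal can coordinate the unsubstituted vinyl group of 8, and this π-activation drives a 1,2-shift of the isopropenyl group from boron to the internal carbon on the face opposite palladium, after which reductive elimination links the aryl carbon (future C8) to the terminal carbon (C1''). The closest known reaction type is the palladium/MandyPhos-catalysed enantioselective conjunctive cross-coupling of vinylboron ate complexes with aryl electrophiles, which has not been shown for a di-ortho-alkoxy aryl iodide combined with an alkenyl migrating group. No ring is closed. The one new stereocentre, C2'', is controlled by the chiral bisphosphine, which decides which face of the bound vinyl group is presented to palladium; because the shift is strictly anti to the metal, this facial choice should translate directly into the R configuration. The step needs chemoselectivity between the two alkenyl groups on boron, and the substrate supplies it: the 1,1-disubstituted isopropenyl group binds palladium less well than vinyl, so it should migrate while vinyl acts as the acceptor. Ring A regiochemistry does not arise because 4 is symmetrical, and plain transfer of an alkenyl group to palladium is disfavoured by the halide-free cationic metal and the tetracoordinate pinacolato boron.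

Step 4
Reactants: 9 (R)-2-{1-[4-methoxy-2,6-bis(methoxymethoxy)phenyl]-3-methylbut-3-en-2-yl}-4,4,5,5-tetramethyl-1,3,2-dioxaborolane
Product: 11 2-[(2R)-2-{[4-methoxy-2,6-bis(methoxymethoxy)phenyl]methyl}-3-methylbut-3-en-1-yl]-4,4,5,5-tetramethyl-1,3,2-dioxaborolane, via chloromethyl borate complex 10 (not isolated)
Conditions: BrCH2Cl, n-BuLi, THF, −78 °C → rt
Reagents that add atoms: bromochloromethane, ClCBr
Why: Matteson homologation: chloromethyllithium, generated in the presence of 9, adds to boron, and C2'' then migrates from boron to the CH2 carbon with loss of chloride; this 1,2-metallate shift retains configuration at the migrating carbon and involves no allylic transposition, so R should be kept.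

Step 5
Reactants: 11 2-[(2R)-2-{[4-methoxy-2,6-bis(methoxymethoxy)phenyl]methyl}-3-methylbut-3-en-1-yl]-4,4,5,5-tetramethyl-1,3,2-dioxaborolane; 12 1-bromo-2-methylpropene
Product: 13 5-methoxy-1,3-bis(methoxymethoxy)-2-[(2R)-5-methyl-2-(prop-1-en-2-yl)hex-4-en-1-yl]benzene
Conditions: Pd(OAc)2 (cat.), RuPhos, KOH, THF/H2O, 70 °C
Reagents that add atoms: none
Why: B-alkyl Suzuki–Miyaura coupling of a primary pinacol boronate with an alkenyl bromide; hydroxide activates boron and the bulky electron-rich biarylphosphine favours reductive elimination over β-hydride loss. The stereocentre is β to boron and takes no part.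

Step 6
Reactants: 13 5-methoxy-1,3-bis(methoxymethoxy)-2-[(2R)-5-methyl-2-(prop-1-en-2-yl)hex-4-en-1-yl]benzene
Product: 15 1-{6-methoxy-2,4-bis(methoxymethoxy)-3-[(2R)-5-methyl-2-(prop-1-en-2-yl)hex-4-en-1-yl]phenyl}ethan-1-one, via aryllithium 14 (not isolated)
Conditions: n-BuLi, THF, 0 °C; then MeC(O)N(OMe)Me, −78 °C → 0 °C; H2O
Reagents that add atoms: N-methoxy-N-methylacetamide, CC(=O)N(C)OC
Why: Directed ortho-metalation at a ring position flanked by OMe and an acetal; the two free positions are interchanged by rotation of the symmetrical ring, so only one product can form. Acylation with a Weinreb amide stops at the ketone.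

Step 7
Reactants: 15 1-{6-methoxy-2,4-bis(methoxymethoxy)-3-[(2R)-5-methyl-2-(prop-1-en-2-yl)hex-4-en-1-yl]phenyl}ethan-1-one
Product: 16 1-{2-hydroxy-6-methoxy-4-(methoxymethoxy)-3-[(2R)-5-methyl-2-(prop-1-en-2-yl)hex-4-en-1-yl]phenyl}ethan-1-one
Conditions: HCl (aq, 3 M), MeOH, 0 °C → rt, stopped at mono-cleavage
Reagents that add atoms: none
Why: Acid-catalysed acetal cleavage that should discriminate the two methoxymethyl ethers: the one ortho to the acetyl group is twisted out of conjugation by its two ortho substituents and is assisted by the carbonyl oxygen, which ends up hydrogen-bonded to the freed phenol, so it should leave well before the para acetal that becomes the C7 ether.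

Step 8
Reactants: 16 1-{2-hydroxy-6-methoxy-4-(methoxymethoxy)-3-[(2R)-5-methyl-2-(prop-1-en-2-yl)hex-4-en-1-yl]phenyl}ethan-1-one
Product: 18 5-methoxy-7-(methoxymethoxy)-8-[(2R)-5-methyl-2-(prop-1-en-2-yl)hex-4-en-1-yl]-4H-chromen-4-one, via enaminone 17 (not isolated)
Conditions: Me2NCH(OMe)2, toluene, 100 °C; then HCl (aq, 1 M), CH2Cl2, rt
Reagents that add atoms: N,N-dimethylformamide dimethyl acetal, COC(OC)N(C)C
Why: Condensation of the methyl ketone with the amide acetal gives the enaminone; mild acid then promotes addition of the phenol to the β-carbon and loss of dimethylamine (addition–elimination), closing ring C as the chromone. The brief biphasic acid treatment should leave the C7 acetal in place.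

Step 9
Reactants: 18 5-methoxy-7-(methoxymethoxy)-8-[(2R)-5-methyl-2-(prop-1-en-2-yl)hex-4-en-1-yl]-4H-chromen-4-one; 19 4-(methoxymethoxy)phenylboronic acid
Product: 20 (2S)-5-methoxy-7-(methoxymethoxy)-2-[4-(methoxymethoxy)phenyl]-8-[(2R)-5-methyl-2-(prop-1-en-2-yl)hex-4-en-1-yl]-2,3-dihydro-4H-chromen-4-one
Conditions: Pd(OCOCF3)2 (cat.), (R)-t-BuPyOx, NH4PF6, H2O, ClCH2CH2Cl, 60 °C
Reagents that add atoms: none
Why: Asymmetric conjugate addition of an arylboronic acid to a chromone under cationic divalent palladium–pyridinooxazoline catalysis: transmetalation, face-selective syn carbopalladation of C2=C3 and protonolysis of the palladium enolate by water; after syn addition the C2–H is anti to palladium, so β-hydride elimination to a flavone is closed. C2 is set by the ligand alone, since C2'' is too remote to interfere, and the chromone alkene is the only electron-poor alkene in 18.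

Step 10
Reactants: 20 (2S)-5-methoxy-7-(methoxymethoxy)-2-[4-(methoxymethoxy)phenyl]-8-[(2R)-5-methyl-2-(prop-1-en-2-yl)hex-4-en-1-yl]-2,3-dihydro-4H-chromen-4-one
Product: 21 kushenol U, (2S)-7-hydroxy-2-(4-hydroxyphenyl)-5-methoxy-8-[(2R)-5-methyl-2-(prop-1-en-2-yl)hex-4-en-1-yl]-2,3-dihydro-4H-chromen-4-one
Conditions: HCl (aq, 3 M), MeOH, rt → 40 °C
Reagents that add atoms: none
Why: Acid-catalysed transacetalisation of both methoxymethyl ethers to methanol; dilute, cool acid of this kind is the usual way to unmask acetal-protected ortho-prenylphenols without ring closure onto the alkene, and mild acid should not epimerise C2.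

## Compound list

1 | 5-methoxyresorcinol | COc1cc(O)cc(O)c1 | starting material
2 | 1-methoxy-3,5-bis(methoxymethoxy)benzene | COCOc1cc(OC)cc(OCOC)c1 | intermediate
3 | [4-methoxy-2,6-bis(methoxymethoxy)phenyl]lithium | [Li]c1c(OCOC)cc(OC)cc1OCOC | intermediate (not isolated)
4 | 2-iodo-5-methoxy-1,3-bis(methoxymethoxy)benzene | COCOc1cc(OC)cc(OCOC)c1I | intermediate
5 | 2-bromopropene | CC(Br)=C | starting material
6 | vinylboronic acid pinacol ester | C=CB1OC(C)(C)C(C)(C)O1 | starting material
7 | isopropenyllithium | [Li]C(C)=C | intermediate (not isolated)
8 | lithium (prop-1-en-2-yl)(vinyl)(pinacolato)borate | [Li+].C=C[B-]1(C(C)=C)OC(C)(C)C(C)(C)O1 | intermediate (not isolated)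
9 | (R)-2-{1-[4-methoxy-2,6-bis(methoxymethoxy)phenyl]-3-methylbut-3-en-2-yl}-4,4,5,5-tetramethyl-1,3,2-dioxaborolane | C=C(C)[C@H](B1OC(C)(C)C(C)(C)O1)Cc1c(OCOC)cc(OC)cc1OCOC | intermediate
10 | lithium chloromethyl ate complex of 9 (boron bears CH2Cl, the pinacolato group and C2'') | [Li+].C=C(C)[C@H]([B-]1(CCl)OC(C)(C)C(C)(C)O1)Cc1c(OCOC)cc(OC)cc1OCOC | intermediate (not isolated)
11 | 2-[(2R)-2-{[4-methoxy-2,6-bis(methoxymethoxy)phenyl]methyl}-3-methylbut-3-en-1-yl]-4,4,5,5-tetramethyl-1,3,2-dioxaborolane | C=C(C)[C@H](CB1OC(C)(C)C(C)(C)O1)Cc1c(OCOC)cc(OC)cc1OCOC | intermediate
12 | 1-bromo-2-methylpropene | CC(C)=CBr | starting material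
13 | 5-methoxy-1,3-bis(methoxymethoxy)-2-[(2R)-5-methyl-2-(prop-1-en-2-yl)hex-4-en-1-yl]benzene | C=C(C)[C@H](CC=C(C)C)Cc1c(OCOC)cc(OC)cc1OCOC | intermediate
14 | {6-methoxy-2,4-bis(methoxymethoxy)-3-[(2R)-5-methyl-2-(prop-1-en-2-yl)hex-4-en-1-yl]phenyl}lithium | C=C(C)[C@H](CC=C(C)C)Cc1c(OCOC)cc(OC)c([Li])c1OCOC | intermediate (not isolated)
15 | 1-{6-methoxy-2,4-bis(methoxymethoxy)-3-[(2R)-5-methyl-2-(prop-1-en-2-yl)hex-4-en-1-yl]phenyl}ethan-1-one | C=C(C)[C@H](CC=C(C)C)Cc1c(OCOC)cc(OC)c(C(C)=O)c1OCOC | intermediate
16 | 1-{2-hydroxy-6-methoxy-4-(methoxymethoxy)-3-[(2R)-5-methyl-2-(prop-1-en-2-yl)hex-4-en-1-yl]phenyl}ethan-1-one | C=C(C)[C@H](CC=C(C)C)Cc1c(OCOC)cc(OC)c(C(C)=O)c1O | intermediate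
17 | (E)-3-(dimethylamino)-1-{2-hydroxy-6-methoxy-4-(methoxymethoxy)-3-[(2R)-5-methyl-2-(prop-1-en-2-yl)hex-4-en-1-yl]phenyl}prop-2-en-1-one | C=C(C)[C@H](CC=C(C)C)Cc1c(OCOC)cc(OC)c(C(=O)/C=C/N(C)C)c1O | intermediate (not isolated)
18 | 5-methoxy-7-(methoxymethoxy)-8-[(2R)-5-methyl-2-(prop-1-en-2-yl)hex-4-en-1-yl]-4H-chromen-4-one | C=C(C)[C@H](CC=C(C)C)Cc1c(OCOC)cc(OC)c2c1OC=CC2=O | intermediate
19 | 4-(methoxymethoxy)phenylboronic acid | COCOc1ccc(B(O)O)cc1 | starting material
20 | (2S)-5-methoxy-7-(methoxymethoxy)-2-[4-(methoxymethoxy)phenyl]-8-[(2R)-5-methyl-2-(prop-1-en-2-yl)hex-4-en-1-yl]-2,3-dihydro-4H-chromen-4-one | C=C(C)[C@H](CC=C(C)C)Cc1c(OCOC)cc(OC)c2c1O[C@H](c1ccc(OCOC)cc1)CC2=O | intermediate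
21 | kushenol U, (2S)-7-hydroxy-2-(4-hydroxyphenyl)-5-methoxy-8-[(2R)-5-methyl-2-(prop-1-en-2-yl)hex-4-en-1-yl]-2,3-dihydro-4H-chromen-4-one | C=C(C)[C@H](CC=C(C)C)Cc1c(O)cc(OC)c2c1O[C@H](c1ccc(O)cc1)CC2=O | target

## Step count and least certain steps

Total step count: 10. Longest linear sequence: 10 steps (1 to 21); compounds 5, 6, 12 and 19 enter as commercial materials.

**Step 3 (key step).** The most likely failure is direct transfer of an alkenyl group from 8 to the crowded arylpalladium species, which would amount to a plain Suzuki coupling. The two ortho acetal groups hinder and can chelate the metal, which slows binding of the vinyl group. Residual bromide or iodide can also displace the alkene from palladium, and the facial selectivity may be eroded. The product is an allylic boronate, so a palladium-promoted 1,3-shift of boron, which would erase C2'', or a second coupling at the C–B bond may follow.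
Fallback, known chemistry, from 4 to 13 (bypassing 9 and 11): commercial racemic lavandulol F1 is resolved by lipase-catalysed acylation with vinyl acetate. The R alcohol is taken to be acylated faster, so that (S)-lavandulol F2 remains; if the enzyme prefers the other enantiomer, the acetate fraction is saponified instead. F2 is converted with I2, PPh3 and imidazole into (S)-lavandulyl iodide F3. Zinc dust with LiCl in THF inserts to give the lavandulylzinc iodide F4. Negishi coupling of F4 with 4 under Pd(OAc)2 and SPhos should then give 13. The descriptor changes from S to R only because the arylmethyl group ranks below isopropenyl; the spatial arrangement is the same.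

**Step 5.** Transmetalation of the β-branched primary boronate may be slow. Protodeboronation can then compete, as can β-hydride loss from the alkylpalladium species, whose β-hydrogen is the tertiary allylic C2''–H.
Fallback from 11 to 13 by Zweifel olefination: 12 and t-BuLi (2 equiv) give (2-methylprop-1-en-1-yl)lithium F5, which adds to 11 to form the alkenyl ate complex F6. Iodine at −78 °C moves the alkyl group from boron to the adjacent alkenyl carbon, and NaOMe then eliminates boron and iodide anti to give the C4''=C5'' alkene of 13.

**Step 7.** The two acetals may not be discriminated, so both are lost or a mixture forms. Prolonged acid also invites attack of a freed phenol on the protonated isopropenyl group.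
Fallback from 15 to 16: both acetals are cleaved deliberately with brief methanolic HCl to give the dihydroxy ketone F7. The non-chelated phenol para to the acetyl group is then realkylated alone with MOMCl and K2CO3 in acetone. The ortho phenol, hydrogen-bonded to the carbonyl group, should stay free.

**Step 9.** Carbopalladation of the electron-rich 5,7-dioxygenated chromone may stall, so that protodeboronation of 19 uses up the boronic acid. The cationic arylpalladium species may also insert into the isopropenyl alkene. The medium is weakly acidic and may loosen an acetal.
Fallback from 18 and 19 to 20 with a different metal and mechanism: asymmetric 1,4-addition under monovalent rhodium, using [RhCl(C2H4)2]2, the electron-poor atropisomeric bisphosphine MeO-F12-BIPHEP and a catalytic amount of KOH in toluene/H2O. Aryl–rhodium species add only to the activated enone and do not undergo Heck-type insertion into isolated alkenes. This fallback, F0, makes no new compound.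

**Step 10.** Protic acid may close the C7 phenol onto the protonated isopropenyl group, forming a chroman, and may cause partial epimerisation at C2 by reversible ring opening.
Fallback from 20 to 21 without protic acid: TMSOTf and 2,2'-bipyridyl in CH2Cl2 at 0 °C exchange both acetals for silyl ethers, giving the bis(trimethylsilyl) ether F8. Neutral aqueous work-up then hydrolyses F8 to 21.

## Further compounds

F1 | step 3 | racemic lavandulol, 5-methyl-2-(prop-1-en-2-yl)hex-4-en-1-ol | C=C(C)C(CC=C(C)C)CO
F2 | step 3 | (S)-lavandulol, (2S)-5-methyl-2-(prop-1-en-2-yl)hex-4-en-1-ol | C=C(C)[C@H](CC=C(C)C)CO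
F3 | step 3 | (S)-lavandulyl iodide, (3S)-3-(iodomethyl)-2,6-dimethylhepta-1,5-diene | C=C(C)[C@H](CC=C(C)C)CI
F4 | step 3 | [(2S)-5-methyl-2-(prop-1-en-2-yl)hex-4-en-1-yl]zinc iodide | C=C(C)[C@H](CC=C(C)C)C[Zn]I
F5 | step 5 | (2-methylprop-1-en-1-yl)lithium | [Li]C=C(C)C
F6 | step 5 | lithium (2-methylprop-1-en-1-yl) ate complex of 11 | [Li+].C=C(C)[C@H](C[B-]1(C=C(C)C)OC(C)(C)C(C)(C)O1)Cc1c(OCOC)cc(OC)cc1OCOC
F7 | step 7 | 1-{2,4-dihydroxy-6-methoxy-3-[(2R)-5-methyl-2-(prop-1-en-2-yl)hex-4-en-1-yl]phenyl}ethan-1-one | C=C(C)[C@H](CC=C(C)C)Cc1c(O)cc(OC)c(C(C)=O)c1O
F0 | step 9 | none | none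
F8 | step 10 | (2S)-5-methoxy-8-[(2R)-5-methyl-2-(prop-1-en-2-yl)hex-4-en-1-yl]-7-(trimethylsilyloxy)-2-[4-(trimethylsilyloxy)phenyl]-2,3-dihydro-4H-chromen-4-one | C=C(C)[C@H](CC=C(C)C)Cc1c(O[Si](C)(C)C)cc(OC)c2c1O[C@H](c1ccc(O[Si](C)(C)C)cc1)CC2=O
A1 | alternative 1 | 3-methoxycyclobut-2-en-1-one | COC1=CC(=O)C1
A2 | alternative 1 | triisopropyl{[(4R)-7-methyl-4-(prop-1-en-2-yl)oct-6-en-1-yn-1-yl]oxy}silane | C=C(C)[C@H](CC=C(C)C)CC#CO[Si](C(C)C)(C(C)C)C(C)C
A3 | alternative 1 | 2-[(2R)-5-methyl-2-(prop-1-en-2-yl)hex-4-en-1-yl]-5-methoxy-3-(triisopropylsilyloxy)phenol | C=C(C)[C@H](CC=C(C)C)Cc1c(O)cc(OC)cc1O[Si](C(C)C)(C(C)C)C(C)C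
A4 | alternative 2 | 6-methoxy-4-(methoxymethoxy)-3-[(2R)-5-methyl-2-(prop-1-en-2-yl)hex-4-en-1-yl]-2-(trimethylsilyl)phenyl trifluoromethanesulfonate | C=C(C)[C@H](CC=C(C)C)Cc1c(OCOC)cc(OC)c(OS(=O)(=O)C(F)(F)F)c1[Si](C)(C)C
A5 | alternative 2 | 3-methoxy-5-(methoxymethoxy)-6-[(2R)-5-methyl-2-(prop-1-en-2-yl)hex-4-en-1-yl]benzyne (aryne between C4a and C8a) | C=C(C)[C@H](CC=C(C)C)CC1=C(OCOC)C=C(OC)C#C1
A6 | alternative 2 | (E)-4-(methoxymethoxy)cinnamic acid | COCOc1ccc(/C=C/C(=O)O)cc1
A7 | alternative 2 | (E)-2'-hydroxy-3'-[(2R)-5-methyl-2-(prop-1-en-2-yl)hex-4-en-1-yl]-6'-methoxy-4,4'-bis(methoxymethoxy)chalcone | C=C(C)[C@H](CC=C(C)C)Cc1c(OCOC)cc(OC)c(C(=O)/C=C/c2ccc(OCOC)cc2)c1O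
A8 | alternative 3 | 5-methoxy-1,3-bis(methoxymethoxy)-2-{[(1R)-2-methylcyclobut-2-en-1-yl]methyl}benzene | CC1=CC[C@@H]1Cc1c(OCOC)cc(OC)cc1OCOC
A9 | alternative 3 | isobutylene | C=C(C)C
A10 | alternative 3 | 5-methoxy-1,3-bis(methoxymethoxy)-2-[(2R)-5-methyl-2-(prop-1-en-2-yl)hex-4-en-1-yl]benzene (identical with 13) | C=C(C)[C@H](CC=C(C)C)Cc1c(OCOC)cc(OC)cc1OCOC
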